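## The problem

The target 16 is a fully aromatic 2-aryl-3-methylbenzofuran without stereocentres, so the difficulties are regiochemistry and functional-group tolerance, not configuration. The benzo ring carries three contiguous substituents: methoxy at C5, a free hydroxyl at C6, and an allyl group at C7 lodged between that hydroxyl and the ring-fusion carbon C7a. Only C4 is unsubstituted. The furan ring must be built with the methyl group on C3 (next to the benzo ring) and the 3,4,5-trimethoxyphenyl group on C2 (next to oxygen). One oxygen of five stays free while four are methyl ethers, so O6 needs a protecting group that can be told apart from methyl. The terminal allyl alkene is the most fragile element: it adds electrophilic bromine, is reduced by hydrogenation, migrates into conjugation under hot base or palladium hydrides, and can enter Heck chemistry. The free electron-rich phenol is easily oxidised, so both groups are best introduced or unmasked late. The fragment O1–C7a–C3a–C3(CH3)=C2 of the target is the fragment O1–C8a–C4a–C4(CH3)=C3 of a 4-methylcoumarin, one carbon short of the lactone carbonyl. The 6-oxygen of the benzofuran corresponds to the coumarin 7-oxygen, which is para to C4a and activates coumarin C3 for bromination; this makes a lactone-to-furan ring contraction possible. The C5 methoxy group blocks one of the two positions ortho to O6, so an allyl group migrating from O6 can only arrive at C7.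

## Retrosynthesis

**C7–allyl bond.** Target 16 is cut at the C7–CH2 bond and traced to the allyl ether 15 by an aromatic Claisen rearrangement. Direct C-allylation of the phenol would give O/C mixtures, and carrying the allyl group from the start would expose it to bromination, hot base, palladium and hydrogenation. The rearrangement is asked only to be thermal and clean; its regiochemistry is fixed because C5 is substituted and the para position is the ring-fusion carbon C3a.

**O6–allyl and O6–benzyl bonds.** Ether 15 comes from phenol 13 and allyl bromide 14, and 13 from benzyl ether 12 by hydrogenolysis. Benzyl is chosen because it survives electrophilic bromination, boiling hydroxide and a carbonate base at 170 °C, and is removed without touching methyl ethers. A methyl group here would be indistinguishable from the other four, and an allyl ether would not survive zerovalent palladium in the arylation step.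

**C2–aryl bond.** Compound 12 is cut between C2 and the trimethoxyphenyl ring, giving the benzofuran-2-carboxylic acid 10 and 5-bromo-1,2,3-trimethoxybenzene 11. A decarboxylative cross-coupling uses the carboxyl group as both leaving group and position marker, so no separate halogenation or borylation of the furan is needed. The 3-methyl group blocks the neighbouring position against stray arylation.

**O1–C2 bond (key disconnection).** Acid 10 is traced to the 3-bromo-4-methylcoumarin 8 by a Perkin ring contraction through the ring-opened dianion 9. The cut removes the furan ring and replaces it by a lactone that is far easier to make regioselectively. The methyl group, the ring oxygen and the future C2 carbon are already in place in 8, and the lactone carbonyl is not wasted but becomes the carboxyl handle. The forward reaction must open the lactone and then close the five-membered ring by displacement of a vinylic bromide.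

**C3–Br and O7–benzyl bonds of the coumarin.** Bromide 8 comes from coumarin 7 by electrophilic bromination at C3, and 7 from the hydroxycoumarin 5 and benzyl bromide 6. Benzylation comes first so that the ring positions ortho to a free phenol do not compete with C3 for the brominating agent.

**Coumarin ring.** Coumarin 5 is cut at C4–C4a and O1–C2 into 4-methoxybenzene-1,3-diol 3 and ethyl acetoacetate 4 (Pechmann condensation). The resorcinol has only one unhindered, doubly activated carbon, so the 7-hydroxy-6-methoxy pattern follows from its structure.

**Aryl C–O bond of the diol.** Diol 3 is traced to isovanillin 1 by replacing the formyl group with hydroxyl (Baeyer–Villiger oxidation to formate 2, then methanolysis). Isovanillin already has the methoxy and hydroxyl groups in the right relationship and is a cheap bulk aromatic.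

## Roads not taken

**Alternative 1:** ortho-quinone methide plus sulfur ylide.
- Cut: O1–C2 and C2–C3 of a dihydrobenzofuran.
- Forward key step: Cs2CO3 would convert the sulfone A3 into an ortho-quinone methide and the sulfonium salt A2 into its ylide. The ylide carbon adds to the methide carbon, and the phenoxide then closes the ring with loss of the sulfide, giving the trans dihydrobenzofuran A1.
- Merits: it is convergent, runs under mild base at ambient temperature, forms two bonds in one operation, and brings every substituent in on the two halves.
- Weak points for this target:
  - It creates two stereocentres only to erase them, so a dehydrogenation with a quinone-type oxidant is needed while the allyl group and two electron-rich rings are present, followed by acetal cleavage.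
  - A quinone methide with a methyl on the methide carbon can tautomerise to an ortho-vinylphenol by hydrogen shift.
  - The electron-rich benzylic ylide is only weakly stabilised.
  - A3 is a hexasubstituted benzene whose preparation would cost about as many steps as the coumarin sequence.
- Comparison: this road is better in convergence and in the mildness of its key step. The chosen plan offers intermediates that are aromatic at the right oxidation level throughout, and no oxidation after the allyl group exists.

**Alternative 2:** iron-mediated oxidative C–H etherification.
- Cut: O1–C7a.
- Forward key step: FeCl3 (trivalent iron, used in stoichiometric amount) oxidises the α-aryl propiophenone A4, and the enol oxygen bonds to the ring C–H carbon para to the methoxy group, giving benzofuran A5 directly.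
- Merits: it reaches the benzofuran at the correct oxidation state with no decarboxylation. It is convergent if A4 comes from a ketone α-arylation, and it is probably the shortest of the four routes.
- Weak points for this target:
  - A strong one-electron oxidant and Lewis acid meets a terminal alkene and an isopropyl ether.
  - The regiochemistry is not forced by the structure: it rests on the preference for the C–H para to methoxy (which is also ortho to the allyl group) over the C–H ortho to methoxy.
  - The allyl group must be carried through the palladium-catalysed assembly of A4.
  - The isopropyl ether must finally be cleaved in the presence of four methyl ethers.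
- Comparison: this road is better in step count. The chosen plan has fixed regiochemistry instead: the O1–C7a bond exists from the resorcinol stage, and the allyl group is placed by a rearrangement with a single possible terminus.

**Alternative 3:** anodic phenol–propenylarene annulation.
- Cut: C3–C3a and O1–C2.
- Forward key step: constant-current oxidation of the 4-methoxyphenol A6 gives a phenoxonium ion that is trapped by (E)-isoelemicin A7 in a formal (3+2) annulation, giving the trans dihydrobenzofuran pivalate A8.
- Merits: it is the most direct and biomimetic assembly, uses no metal reagent, and has two simple partners.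
- Weak points for this target:
  - A7 is a trimethoxystyrene that is oxidised at a potential close to that of the phenol, so its own dimerisation competes.
  - The acyloxy group of A6 raises the oxidation potential of the phenol.
  - The allyl group ortho to the hydroxyl is an internal trap for the cation, and attack at the methoxy-bearing carbon leads to quinone ketals.
  - The product again needs dehydrogenation beside an allyl group, plus ester cleavage.
- Comparison: this road is better in brevity and atom economy. The chosen plan is longer but predictable, with each step resting on a well-defined polar or catalytic mechanism and no oxidation in the presence of the alkene.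

Key step: step 5

## Route

Remark on the chemistry: the ring-opened intermediate 9 of step 5 is written as the E isomer, because the lactone ring holds the aryl group and the carboxyl carbon on the same side of the double bond.

Step 1
Reactants: 1 isovanillin (3-hydroxy-4-methoxybenzaldehyde)
Product: 3 4-methoxybenzene-1,3-diol, via 3-hydroxy-4-methoxyphenyl formate 2 (not isolated)
Conditions: mCPBA, CH2Cl2, 0 °C to rt; aq. NaHCO3 wash; then K2CO3 (cat.), MeOH, N2, rt
Reagents that add atoms: 3-chloroperoxybenzoic acid (mCPBA), O=C(OO)c1cccc(Cl)c1
Why: Baeyer–Villiger (Dakin-type) oxidation: the peracid adds to the aldehyde and the aryl group, made migration-prone by the para methoxy group, shifts to oxygen to give formate 2; base-catalysed methanolysis under nitrogen then frees the air-sensitive diol.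

Step 2
Reactants: 3 4-methoxybenzene-1,3-diol; 4 ethyl acetoacetate
Product: 5 7-hydroxy-6-methoxy-4-methylchromen-2-one
Conditions: 75% aq. H2SO4, 0 °C to rt
Reagents that add atoms: none
Why: Pechmann condensation: the ketone carbon bonds to C6 of 3 (ortho to one hydroxyl, para to the other), then lactonisation and dehydration give the 4-methylcoumarin. The carbon between the two hydroxyls is too crowded and C4 bears the methoxy group, so the 7-hydroxy-6-methoxy pattern results.

Step 3
Reactants: 5 7-hydroxy-6-methoxy-4-methylchromen-2-one; 6 benzyl bromide
Product: 7 7-(benzyloxy)-6-methoxy-4-methylchromen-2-one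
Conditions: K2CO3, acetone, reflux
Reagents that add atoms: none
Why: Williamson ether synthesis on the only hydroxyl, which is acidic (vinylogous carboxylic acid) and alkylates cleanly by SN2 with the benzylic bromide.

Step 4
Reactants: 7 7-(benzyloxy)-6-methoxy-4-methylchromen-2-one
Product: 8 7-(benzyloxy)-3-bromo-6-methoxy-4-methylchromen-2-one
Conditions: NBS, MeCN, 80 °C, dark
Reagents that add atoms: N-bromosuccinimide, O=C1CCC(=O)N1Br
Why: Electrophilic bromination of a push–pull alkene: the 7-alkoxy group, para to C4a, feeds electron density through C4a–C4=C3, making C3 the most nucleophilic carbon, and loss of the C3 proton restores the coumarin. A polar solvent without light or initiator suppresses radical bromination of the methyl and benzylic CH2 groups; the reaction is known for 6,7-dialkoxy-4-methylcoumarins.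

Step 5
Reactants: 8 7-(benzyloxy)-3-bromo-6-methoxy-4-methylchromen-2-one
Product: 10 6-(benzyloxy)-5-methoxy-3-methylbenzofuran-2-carboxylic acid, via ring-opened bromobutenoate dianion 9 (not isolated)
Conditions: NaOH (3 equiv), EtOH–H2O, reflux; then aq. HCl to pH 1, 0 °C
Reagents that add atoms: sodium hydroxide, [Na+].[OH-]
Why: Perkin coumarin-to-benzofuran ring contraction: hydroxide adds to the lactone carbonyl of 8 and opens the ring to dianion 9, in which the aryl group and the carboxylate stay cis on the alkene (E descriptor) and the bromine is therefore trans to the aryl group. The phenoxide oxygen then attacks the bromine-bearing alkene carbon (former coumarin C3) and bromide leaves, forming O1–C2 of the benzofuran; this is an intramolecular vinylic substitution, either by addition to a transient benzylic carbanion that expels bromide or by in-plane displacement with the oxygen entering from the side remote from the departing bromine. The furan ring is closed in a formally 5-endo-trig mode, tolerated here because nucleophile, alkene and leaving group are held coplanar by conjugation and the product is aromatic. The closest known reaction type is the Perkin rearrangement of 3-halocoumarins to benzofuran-2-carboxylic acids, established for 3-bromo-4-methylcoumarins bearing alkoxy groups at C6 and C7. No stereocentre is formed. The selectivity needed is chemoselectivity: ring closure must outrun hydroxide attack at the vinylic carbon, and the phenoxide (made more nucleophilic by the para methoxy group) together with excess hydroxide at reflux secures it, while any unclosed 9 only relactonises to 8 on acidification and can be resubmitted. The benzyl and methyl ethers are inert to hot aqueous hydroxide, the former 4-methyl group arrives as the C3 methyl, and the lactone carbonyl becomes the C2 carboxyl used in step 6.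

Step 6
Reactants: 10 6-(benzyloxy)-5-methoxy-3-methylbenzofuran-2-carboxylic acid; 11 5-bromo-1,2,3-trimethoxybenzene
Product: 12 6-(benzyloxy)-5-methoxy-3-methyl-2-(3,4,5-trimethoxyphenyl)benzofuran
Conditions: Pd[P(t-Bu)3]2 (5 mol %), n-Bu4NCl (1 equiv), Cs2CO3 (1.5 equiv), DMF, 170 °C (sealed vessel, microwave)
Reagents that add atoms: none
Why: Palladium-catalysed decarboxylative cross-coupling of a heteroaromatic 2-carboxylic acid with an aryl bromide: oxidative addition of 11 to zerovalent palladium, exchange of bromide for the caesium carboxylate, loss of CO2 to a 2-benzofuranyl(aryl)palladium species and reductive elimination form the C2–aryl bond where the carboxyl sat. The 3-methyl group shuts off the competing C3 arylation, and 3-methylbenzofuran-2-carboxylic acids are established substrates of this coupling.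

Step 7
Reactants: 12 6-(benzyloxy)-5-methoxy-3-methyl-2-(3,4,5-trimethoxyphenyl)benzofuran
Product: 13 5-methoxy-3-methyl-2-(3,4,5-trimethoxyphenyl)benzofuran-6-ol
Conditions: H2 (1 atm), 10% Pd/C, EtOAc–MeOH, rt
Reagents that add atoms: none
Why: Hydrogenolysis of the benzyl ether leaves the four methyl ethers untouched. The tetrasubstituted C2=C3 bond is part of the aromatic 2-arylbenzofuran and should resist reduction at room temperature and atmospheric pressure if the reaction is stopped after one equivalent of hydrogen.

Step 8
Reactants: 13 5-methoxy-3-methyl-2-(3,4,5-trimethoxyphenyl)benzofuran-6-ol; 14 allyl bromide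
Product: 15 6-(allyloxy)-5-methoxy-3-methyl-2-(3,4,5-trimethoxyphenyl)benzofuran
Conditions: K2CO3, acetone, reflux
Reagents that add atoms: none
Why: Williamson O-allylation (SN2) of the only free phenol; with carbonate in acetone the phenoxide alkylates on oxygen.

Step 9
Reactants: 15 6-(allyloxy)-5-methoxy-3-methyl-2-(3,4,5-trimethoxyphenyl)benzofuran
Product: 16 7-allyl-5-methoxy-3-methyl-2-(3,4,5-trimethoxyphenyl)benzofuran-6-ol
Conditions: N,N-diethylaniline, 200 °C, argon (sealed tube)
Reagents that add atoms: none
Why: Aromatic Claisen rearrangement: [3,3]-sigmatropic shift of the allyl group from O6 to the ortho carbon, then tautomerisation of the dienone to the phenol. C5 bears the methoxy group and the para position is the ring-fusion carbon C3a, so C7 is the only carbon at which rearomatisation is possible, and the allyl group arrives with its terminal alkene intact.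

## Compound list

1 | isovanillin (3-hydroxy-4-methoxybenzaldehyde) | COc1ccc(C=O)cc1O | starting material
2 | 3-hydroxy-4-methoxyphenyl formate | COc1ccc(OC=O)cc1O | intermediate (not isolated)
3 | 4-methoxybenzene-1,3-diol | COc1ccc(O)cc1O | intermediate
4 | ethyl acetoacetate | CCOC(=O)CC(C)=O | starting material
5 | 7-hydroxy-6-methoxy-4-methylchromen-2-one | Cc1cc(=O)oc2cc(O)c(OC)cc12 | intermediate
6 | benzyl bromide | BrCc1ccccc1 | starting material
7 | 7-(benzyloxy)-6-methoxy-4-methylchromen-2-one | Cc1cc(=O)oc2cc(OCc3ccccc3)c(OC)cc12 | intermediate
8 | 7-(benzyloxy)-3-bromo-6-methoxy-4-methylchromen-2-one | Cc1c(Br)c(=O)oc2cc(OCc3ccccc3)c(OC)cc12 | intermediate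
9 | disodium (E)-3-[4-(benzyloxy)-5-methoxy-2-oxidophenyl]-2-bromobut-2-enoate | C/C(=C(\Br)C(=O)[O-])c1cc(OC)c(OCc2ccccc2)cc1[O-].[Na+].[Na+] | intermediate (not isolated)
10 | 6-(benzyloxy)-5-methoxy-3-methylbenzofuran-2-carboxylic acid | Cc1c(C(=O)O)oc2cc(OCc3ccccc3)c(OC)cc12 | intermediate
11 | 5-bromo-1,2,3-trimethoxybenzene | COc1cc(Br)cc(OC)c1OC | starting material
12 | 6-(benzyloxy)-5-methoxy-3-methyl-2-(3,4,5-trimethoxyphenyl)benzofuran | Cc1c(-c2cc(OC)c(OC)c(OC)c2)oc2cc(OCc3ccccc3)c(OC)cc12 | intermediate
13 | 5-methoxy-3-methyl-2-(3,4,5-trimethoxyphenyl)benzofuran-6-ol | Cc1c(-c2cc(OC)c(OC)c(OC)c2)oc2cc(O)c(OC)cc12 | intermediate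
14 | allyl bromide | C=CCBr | starting material
15 | 6-(allyloxy)-5-methoxy-3-methyl-2-(3,4,5-trimethoxyphenyl)benzofuran | C=CCOc1cc2oc(-c3cc(OC)c(OC)c(OC)c3)c(C)c2cc1OC | intermediate
16 | 7-allyl-5-methoxy-3-methyl-2-(3,4,5-trimethoxyphenyl)benzofuran-6-ol | C=CCc1c(O)c(OC)cc2c(C)c(-c3cc(OC)c(OC)c(OC)c3)oc12 | target

## Step count and risk

Total steps: 9. Longest linear sequence: 9 steps, from isovanillin 1 to target 16; compounds 4, 6, 11 and 14 enter as single reagents.

**Step 5 (key step).** The lactone opening is fast, but ring closure at a tetrasubstituted, electron-rich bromoalkene may be slow. Incomplete closure would be followed by relactonisation on acidification, and prolonged heating invites loss of hydrogen bromide or of the carboxyl group. The fallback abandons the ring contraction and builds the same acid by O-alkylation and intramolecular aldol condensation. It sets out from diol 3. Acetylation with acetic acid and BF3·OEt2 at the carbon para to one hydroxyl should give 1-(2,4-dihydroxy-5-methoxyphenyl)ethanone F1. Benzylation of the non-chelated 4-hydroxyl with 6 and K2CO3 in acetone should give 1-[4-(benzyloxy)-2-hydroxy-5-methoxyphenyl]ethanone F2. Heating F2 with ethyl bromoacetate and K2CO3 in DMF alkylates the remaining phenol, and the resulting ester enolate condenses onto the ketone with loss of water to give ethyl 6-(benzyloxy)-5-methoxy-3-methylbenzofuran-2-carboxylate F3. Saponification with NaOH in aqueous ethanol and acidification bring the route back at acid 10.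

**Step 6.** Protodecarboxylation of the carboxylate at 170 °C may outpace aryl transfer, oxidative addition of the electron-rich bromide 11 may be slow, and homocoupling of the aryl halide may intrude. The fallback makes the decarboxylation deliberate and forms the biaryl bond by C–H activation instead. It starts from acid 10. Protodecarboxylation with catalytic Ag2CO3 and acetic acid in DMSO at 120 °C should give 6-(benzyloxy)-5-methoxy-3-methylbenzofuran F4. Direct arylation of its only free furan position with 11 (Pd(OAc)2, PCy3·HBF4, pivalic acid, K2CO3, DMA, 100 °C; concerted metalation–deprotonation) returns to 12.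

**Step 4.** Site selectivity may erode through electrophilic attack on the activated benzo ring (C8 or C5) or radical bromination of the 4-methyl or benzylic CH2 group. The fallback introduces the halogen together with the ring, so no selective halogenation is needed. It starts from diol 3. Pechmann condensation with ethyl 2-chloroacetoacetate in 75% aq. H2SO4 should give 3-chloro-7-hydroxy-6-methoxy-4-methylchromen-2-one F5. Benzylation with 6 and K2CO3 gives 7-(benzyloxy)-3-chloro-6-methoxy-4-methylchromen-2-one F6. The same hydroxide-induced contraction, with chloride as the slower leaving group and longer reflux, delivers acid 10.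

**Step 1.** The peracid may over-oxidise the free electron-rich phenol (ring hydroxylation, quinone formation), and the diol may be oxidised by air during basic methanolysis. The fallback masks the phenol before the oxidation. It starts from 1. Benzylation with 6 and K2CO3 gives 3-(benzyloxy)-4-methoxybenzaldehyde F7. Peracid oxidation gives 3-(benzyloxy)-4-methoxyphenyl formate F8, and methanolysis gives 3-(benzyloxy)-4-methoxyphenol F9. Hydrogenolysis over 10% Pd/C under neutral conditions returns to diol 3.

**Step 9.** At 200 °C the rearrangement may be accompanied by secondary reactions of the product: addition of the phenol to the new alkene to form a dihydrofuran, migration of the double bond into conjugation, or ether cleavage. The fallback replaces the sigmatropic shift by halogenation and cross-coupling. It starts from phenol 13. Bromination with N-bromosuccinimide in CH2Cl2 at low temperature, at the only position ortho to the free hydroxyl, should give 7-bromo-5-methoxy-3-methyl-2-(3,4,5-trimethoxyphenyl)benzofuran-6-ol F10. Stille coupling with allyltributylstannane and Pd(PPh3)4 in toluene at 100 °C then gives target 16.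

## Further compounds

F1 | step 5 | 1-(2,4-dihydroxy-5-methoxyphenyl)ethanone | CC(=O)c1cc(OC)c(O)cc1O
F2 | step 5 | 1-[4-(benzyloxy)-2-hydroxy-5-methoxyphenyl]ethanone | CC(=O)c1cc(OC)c(OCc2ccccc2)cc1O
F3 | step 5 | ethyl 6-(benzyloxy)-5-methoxy-3-methylbenzofuran-2-carboxylate | CCOC(=O)c1oc2cc(OCc3ccccc3)c(OC)cc2c1C
F4 | step 6 | 6-(benzyloxy)-5-methoxy-3-methylbenzofuran | Cc1coc2cc(OCc3ccccc3)c(OC)cc12
F5 | step 4 | 3-chloro-7-hydroxy-6-methoxy-4-methylchromen-2-one | Cc1c(Cl)c(=O)oc2cc(O)c(OC)cc12
F6 | step 4 | 7-(benzyloxy)-3-chloro-6-methoxy-4-methylchromen-2-one | Cc1c(Cl)c(=O)oc2cc(OCc3ccccc3)c(OC)cc12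
F7 | step 1 | 3-(benzyloxy)-4-methoxybenzaldehyde | COc1ccc(C=O)cc1OCc1ccccc1
F8 | step 1 | 3-(benzyloxy)-4-methoxyphenyl formate | COc1ccc(OC=O)cc1OCc1ccccc1
F9 | step 1 | 3-(benzyloxy)-4-methoxyphenol | COc1ccc(O)cc1OCc1ccccc1
F10 | step 9 | 7-bromo-5-methoxy-3-methyl-2-(3,4,5-trimethoxyphenyl)benzofuran-6-ol | Cc1c(-c2cc(OC)c(OC)c(OC)c2)oc2c(Br)c(O)c(OC)cc12
A1 | alternative 1 | trans-7-allyl-5-methoxy-6-(methoxymethoxy)-3-methyl-2-(3,4,5-trimethoxyphenyl)-2,3-dihydrobenzofuran (racemic, relative configuration shown) | C[C@H]1[C@H](c2cc(OC)c(OC)c(OC)c2)Oc2c1cc(OC)c(OCOC)c2CC=C
A2 | alternative 1 | dimethyl(3,4,5-trimethoxybenzyl)sulfonium bromide | COc1cc(C[S+](C)C)cc(OC)c1OC.[Br-]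
A3 | alternative 1 | 2-allyl-4-methoxy-3-(methoxymethoxy)-6-[1-(4-methylphenylsulfonyl)ethyl]phenol (racemic) | C=CCc1c(O)c(C(C)S(=O)(=O)c2ccc(C)cc2)cc(OC)c1OCOC
A4 | alternative 2 | 2-(3-allyl-4-isopropoxy-5-methoxyphenyl)-1-(3,4,5-trimethoxyphenyl)propan-1-one (racemic) | C=CCc1cc(C(C)C(=O)c2cc(OC)c(OC)c(OC)c2)cc(OC)c1OC(C)C
A5 | alternative 2 | 7-allyl-6-isopropoxy-5-methoxy-3-methyl-2-(3,4,5-trimethoxyphenyl)benzofuran | C=CCc1c(OC(C)C)c(OC)cc2c(C)c(-c3cc(OC)c(OC)c(OC)c3)oc12
A6 | alternative 3 | 2-allyl-3-hydroxy-6-methoxyphenyl pivalate | C=CCc1c(O)ccc(OC)c1OC(=O)C(C)(C)C
A7 | alternative 3 | (E)-isoelemicin, 1,2,3-trimethoxy-5-[(E)-prop-1-enyl]benzene | C/C=C/c1cc(OC)c(OC)c(OC)c1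
A8 | alternative 3 | trans-7-allyl-5-methoxy-3-methyl-2-(3,4,5-trimethoxyphenyl)-2,3-dihydrobenzofuran-6-yl pivalate (racemic, relative configuration shown) | C[C@H]1[C@H](c2cc(OC)c(OC)c(OC)c2)Oc2c1cc(OC)c(OC(=O)C(C)(C)C)c2CC=C
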